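**Retrosynthetic overview**

- The target is cut at C3–C3a and O1–C2 in one operation: an oxidative 8–5′ cross-coupling of sinapyl 4-hydroxybenzoate with coniferyl 4-hydroxybenzoate, the acylated monolignols of p-hydroxybenzoylated palm lignin, with both esters already in place and no protecting groups.
- The only ring formed is the dihydrofuran ring. The C–C bond comes first (C8 of the sinapyl unit to C5 of the coniferyl unit, sets C3), then the C–O bond by 5-exo attack of the phenol on the p-quinone methide (sets C2, trans). A chiral iron phosphate catalyst is meant to control the absolute sense; this is an untested proposal.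
- Each monolignol ester comes from cross-metathesis of a 4-vinylphenol with allyl 4-hydroxybenzoate.
- 4-Vinylsyringol comes from sinapic acid by decarboxylation; 4-vinylguaiacol and the allyl ester are bought.

Assumption: allyl 4-hydroxybenzoate and 2-methoxy-4-vinylphenol are bought as catalogue chemicals, and in step 4 whichever ligand enantiomer delivers the drawn configuration is taken; the sense of induction of this new reaction must be found in a first run.

**Route**

Step 1
Reactants: 1 sinapic acid [(E)-3-(4-hydroxy-3,5-dimethoxyphenyl)prop-2-enoic acid]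
Product: 2 4-vinylsyringol (2,6-dimethoxy-4-vinylphenol)
Conditions: DBU (1 equiv), DMF, microwave, 130 °C, 20 min, N2; used at once
Reagents that add atoms: none
Why: Base-mediated decarboxylation of a 4-hydroxycinnamic acid, in which the phenolate tautomerises to a quinone methide that is a vinylogous β-keto acid and loses CO2 to give the 4-vinylphenol, with no stereocentre involved.

Step 2
Reactants: 2 4-vinylsyringol; 3 allyl 4-hydroxybenzoate
Product: 4 sinapyl 4-hydroxybenzoate [(E)-3-(4-hydroxy-3,5-dimethoxyphenyl)prop-2-enyl 4-hydroxybenzoate]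
Conditions: second-generation Hoveyda–Grubbs catalyst RuCl2(H2IMes)(=CH-C6H4-2-OiPr) (4 mol %), 3 (3 equiv), CH2Cl2, 40 °C, Ar sparge
Reagents that add atoms: none
Why: Olefin cross-metathesis of a styrene with an allylic ester, both tolerated as free phenols by ruthenium carbenes, driven by loss of ethene and giving the conjugated (E)-alkene as the thermodynamic product, with excess 3 holding back stilbene formation.

Step 3
Reactants: 5 4-vinylguaiacol (2-methoxy-4-vinylphenol); 3 allyl 4-hydroxybenzoate
Product: 6 coniferyl 4-hydroxybenzoate [(E)-3-(4-hydroxy-3-methoxyphenyl)prop-2-enyl 4-hydroxybenzoate]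
Conditions: second-generation Hoveyda–Grubbs catalyst RuCl2(H2IMes)(=CH-C6H4-2-OiPr) (4 mol %), 3 (3 equiv), CH2Cl2, 40 °C, Ar sparge
Reagents that add atoms: none
Why: The same olefin cross-metathesis as in step 2, with ethene loss as the driving force and (E)-selectivity from conjugation of the new alkene with the arene.

Step 4
Reactants: 4 sinapyl 4-hydroxybenzoate; 6 coniferyl 4-hydroxybenzoate
Product: 8 quiquesetinerviusin B [(2S,3R)-trans-dihydrobenzofuran; full name in the compound list], via p-quinone methide 7 (not isolated)
Conditions: FeL3 (5 mol %, the one enantiomer that delivers 8; L = 3,3′-bis(2,4,6-triisopropylphenyl)-1,1′-binaphthyl-2,2′-diyl phosphate), t-BuOOt-Bu (1.2 equiv), 6 (2 equiv), 4 added over 6 h, ClCH2CH2Cl/HFIP 9:1, 0 °C, Ar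
Reagents that add atoms: none
Why: Proposed new method: the guaiacyl phenol of 6 binds the chiral trivalent iron phosphate as a phenoxide and is oxidised to a metal-bound phenoxyl radical whose oxygen is blocked against 8–O–4 coupling, its C5 then bonds to C8 of the more electron-rich 4-hydroxystyrene 4 held by a P=O···HO hydrogen bond in the chiral pocket, which sets the (R)-centre that becomes C3, a further one-electron oxidation and tautomerisation give p-quinone methide 7, and 5-exo oxa-1,6-addition of the regenerated phenol anti to the CH2O-ester arm sets C2 as (S), trans to C3; the closest known reactions are the FeCl3-catalysed oxidative phenol–olefin [3+2] coupling to trans-2-aryl-2,3-dihydrobenzofurans, the enantioselective oxidative phenol coupling with chiral FeL3-type phosphate complexes, and the racemic Ag2O or peroxidase 8–5′ dehydrodimerisation of monolignols.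

**Compound list**

1 | sinapic acid, (E)-3-(4-hydroxy-3,5-dimethoxyphenyl)prop-2-enoic acid | COc1cc(/C=C/C(=O)O)cc(OC)c1O | starting material
2 | 4-vinylsyringol, 2,6-dimethoxy-4-vinylphenol | C=Cc1cc(OC)c(O)c(OC)c1 | intermediate
3 | allyl 4-hydroxybenzoate | C=CCOC(=O)c1ccc(O)cc1 | starting material
4 | sinapyl 4-hydroxybenzoate, (E)-3-(4-hydroxy-3,5-dimethoxyphenyl)prop-2-enyl 4-hydroxybenzoate | COc1cc(/C=C/COC(=O)c2ccc(O)cc2)cc(OC)c1O | intermediate
5 | 4-vinylguaiacol, 2-methoxy-4-vinylphenol | C=Cc1ccc(O)c(OC)c1 | starting material
6 | coniferyl 4-hydroxybenzoate, (E)-3-(4-hydroxy-3-methoxyphenyl)prop-2-enyl 4-hydroxybenzoate | COc1cc(/C=C/COC(=O)c2ccc(O)cc2)ccc1O | intermediate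
7 | p-quinone methide, 2,6-dimethoxy-4-[(2R)-2-aryl-3-(4-hydroxybenzoyloxy)propylidene]cyclohexa-2,5-dien-1-one, aryl = 2-hydroxy-3-methoxy-5-[(E)-3-(4-hydroxybenzoyloxy)prop-1-enyl]phenyl (not isolated) | O=C1C(OC)=CC(=C[C@@H](COC(=O)c2ccc(O)cc2)c2cc(/C=C/COC(=O)c3ccc(O)cc3)cc(OC)c2O)C=C1OC | intermediate
8 | quiquesetinerviusin B, [(2S,3R)-2-(4-hydroxy-3,5-dimethoxyphenyl)-7-methoxy-5-[(E)-3-(4-hydroxybenzoyloxy)prop-1-enyl]-2,3-dihydrobenzofuran-3-yl]methyl 4-hydroxybenzoate | COc1cc([C@H]2Oc3c(OC)cc(/C=C/COC(=O)c4ccc(O)cc4)cc3[C@@H]2COC(=O)c2ccc(O)cc2)cc(OC)c1O | target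

**Count and risks**

Total step count: 4. Longest linear sequence: 3 steps (1 → 2 → 4 → 8).

The three steps most likely to fail:

Step 4 is the main risk. The asymmetric cross-coupling is unprecedented, and neither its enantioselectivity nor its cross-selectivity is known. Expected problems are homo-coupling of 4 (8–8) and of 6 (8–5), ionisation of the allylic esters in HFIP, and over-oxidation of the syringyl phenol of 8. The fallback sets out from 4 and 6 and comes back to the route at 8. The 1:2 mixture of 4 and 6 is oxidised with horseradish peroxidase and H2O2 in acetone/pH 5 acetate buffer, the classical racemic dehydrodimerisation. This gives the trans-phenylcoumaran as 8 together with its mirror image, the (2R,3S)-enantiomer of 8 F1. The two are separated by preparative HPLC on an amylose tris(3,5-dimethylphenylcarbamate) phase, so stereocontrol moves from the catalyst to a resolution. The same column can polish material of incomplete ee from step 4.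

Step 2 is the second risk. The very electron-rich 4-vinylsyringol may oligomerise or self-metathesise to the stilbene faster than it crosses with 3. The fallback sets out from 1 and comes back at 4, bypassing step 1 and the metathesis. Fischer esterification (MeOH, H2SO4, reflux) gives methyl sinapate F2. Reduction with i-Bu2AlH in toluene at 0 °C gives sinapyl alcohol F3. A Mitsunobu esterification (PPh3, DIAD, THF, 0 °C) with free 4-hydroxybenzoic acid then gives 4; the carboxylic acid reacts in preference to the phenols.

Step 3 is the third risk, for the same reason in milder form. The fallback sets out from 5 and comes back at 6, with the phenol masked during the metathesis. Acetylation (Ac2O, pyridine) gives 2-methoxy-4-vinylphenyl acetate F4. Cross-metathesis with 3 under the step 3 conditions gives 4-O-acetylconiferyl 4-hydroxybenzoate F5. Hydrazine acetate in DMF at room temperature then removes the phenolic acetate selectively, leaving the allylic benzoate, and gives 6.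

**Further compounds**

F1 | step 4 | (2R,3S)-enantiomer of 8 | COc1cc([C@@H]2Oc3c(OC)cc(/C=C/COC(=O)c4ccc(O)cc4)cc3[C@H]2COC(=O)c2ccc(O)cc2)cc(OC)c1O
F2 | step 2 | methyl sinapate, methyl (E)-3-(4-hydroxy-3,5-dimethoxyphenyl)prop-2-enoate | COC(=O)/C=C/c1cc(OC)c(O)c(OC)c1
F3 | step 2 | sinapyl alcohol, (E)-3-(4-hydroxy-3,5-dimethoxyphenyl)prop-2-en-1-ol | COc1cc(/C=C/CO)cc(OC)c1O
F4 | step 3 | 2-methoxy-4-vinylphenyl acetate | C=Cc1ccc(OC(C)=O)c(OC)c1
F5 | step 3 | 4-O-acetylconiferyl 4-hydroxybenzoate, (E)-3-(4-acetoxy-3-methoxyphenyl)prop-2-enyl 4-hydroxybenzoate | COc1cc(/C=C/COC(=O)c2ccc(O)cc2)ccc1OC(C)=O
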